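**Retrosynthetic overview**
- The target is reached from a macrocyclic 2,8,9,14‑tetraol 12‑silyl ether by acetylation and desilylation. The ten‑membered ring is closed last, by ring‑closing metathesis at C5=C6.
- The hydroxy‑γ‑lactone (C7, C8, C17) comes from Shi epoxidation of an (E)‑C7=C8 dienol and epoxide‑opening lactonisation by the C19 ester. The C9 carbinol comes from Felkin reduction of a dienone made by Horner–Wadsworth–Emmons olefination.
- Ring A (C1, C10, C11) comes from a hydrogen‑bond‑catalysed Diels–Alder reaction of an aminosiloxy diene with an ester‑bearing 2‑methyl enal. C2 is set by chelation‑controlled Grignard addition, O14 by a tethered oxa‑Michael addition, C12 by SmI2 reduction.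
- Ring order: ring A (cyclohexane), then the γ‑lactone, then the ten‑membered ring.

Assumption: (R,R)‑1‑naphthyl‑TADDOL is taken to shield the enal face that gives the C1/C10 configuration drawn (by analogy with methacrolein); if the sense is opposite, the (S,S)‑catalyst is used. Locants C1–C20 in names are the briarane numbers of the target.

**Route**

Step 1
Reactants: 1 (E)-1-(dimethylamino)pent-1-en-3-one; 2 tert-butyldimethylsilyl chloride
Product: 4 (1E,3Z)-3-[(tert-butyldimethylsilyl)oxy]-N,N-dimethylpenta-1,3-dien-1-amine, via potassium dienolate 3 (not isolated)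
Conditions: KN(SiMe3)2, THF, −78 °C; then 2, −78 °C → rt
Reagents that add atoms: tert-butyldimethylsilyl chloride, CC(C)(C)[Si](C)(C)Cl
Why: Kinetic deprotonation of the vinylogous amide at the ethyl CH2 gives the Z(O)‑enolate, and O‑silylation (silyl enol ether formation) gives the (3Z)‑aminosiloxy diene; no stereocentre is formed.

Step 2
Reactants: 4 aminosiloxy diene; 5 ethyl (E)-3-methyl-4-oxobut-2-enoate; 6 4-bromo-2-methylbut-1-ene
Product: 9 ethyl 2-[(1R)-1-hydroxy-4-methylpent-4-enyl]-2,6-dimethyl-5-oxocyclohex-3-ene-1-carboxylate (11-epimer), via Diels–Alder cycloadduct 7 (not isolated), via bromomagnesium alkoxide 8 (not isolated)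
Conditions: (4R,5R)-2,2-dimethyl-α,α,α′,α′-tetra(naphth-1-yl)-1,3-dioxolane-4,5-dimethanol (1-naphthyl-TADDOL, 20 mol %), toluene, −78 °C; then BrMgCH2CH2C(CH3)=CH2 (from 6 and Mg, THF), −78 °C; then 1 M HCl, THF, 0 °C
Reagents that add atoms: ethyl (E)-3-methyl-4-oxobut-2-enoate, CCOC(=O)/C=C(\C)C=O; 4-bromo-2-methylbut-1-ene (as its Grignard reagent), C=C(C)CCBr
Why: Proposed new method: a TADDOL hydroxyl hydrogen‑bonds the formyl oxygen of 5, lowering its LUMO while the naphthyl groups screen one enantioface, so the diene should add endo with its methyl‑bearing terminus at the ester‑bearing carbon (β to CHO), which fixes C1 and C10 (CHO trans to CO2Et from the E‑dienophile) and puts the C11 methyl and NMe2 cis to CHO; the cis β‑amino aldehyde then chelates magnesium so the Grignard reagent attacks anti to the ring branch (2R), and acid hydrolysis with β‑elimination of Me2NH unveils the enone; the closest known reaction type is the TADDOL‑catalysed Diels–Alder reaction of 1‑amino‑3‑siloxybutadiene with α‑substituted acroleins, here extended to a 4‑substituted diene and a trisubstituted, ester‑activated enal.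

Step 3
Reactants: 9 enone carbinol (11-epimer)
Product: 11 ethyl 2-[(1R)-1-hydroxy-4-methylpent-4-enyl]-2,6-dimethyl-5-oxocyclohex-3-ene-1-carboxylate (C11 as in the target), via dilithium dienolate 10 (not isolated)
Conditions: LiN(SiMe3)2 (2.2 equiv), THF, −78 °C; then AcOH, −78 °C
Reagents that add atoms: none
Why: Enolate formation and kinetic protonation: the cross‑conjugated α′‑dienolate is protonated on carbon anti to the pseudoaxial C10 ester, which turns the C11 methyl cis to the ester as in the target.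

Step 4
Reactants: 11 enone carbinol; 12 acetaldehyde
Product: 14 cis-fused O2,O14-ethylidene acetal ketone (C9 ethyl ester), via hemiacetal 13 (not isolated)
Conditions: 12 (5 equiv), N-[3,5-bis(trifluoromethyl)phenyl]-N′-[2-(dimethylamino)ethyl]thiourea (10 mol %), CH2Cl2, 0 °C → rt
Reagents that add atoms: acetaldehyde, CC=O
Why: Hemiacetal‑tethered intramolecular oxa‑Michael addition under bifunctional amine–thiourea catalysis: the hemiacetal oxygen anchored on O2 reaches C14 only by axial attack on the face of the C2 branch, giving the cis‑fused 1,3‑dioxane (O14 cis to C2) with the acetal methyl equatorial.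

Step 5
Reactants: 14 acetal ketone
Product: 15 (12S)-alcohol of 14
Conditions: SmI2 (2.5 equiv), MeOH, THF, 0 °C
Reagents that add atoms: none
Why: Single‑electron (ketyl) reduction of the β‑alkoxy ketone by divalent samarium with methanol as proton source gives the thermodynamically preferred equatorial alcohol syn to O14 (12S) and leaves the ester untouched.

Step 6
Reactants: 15 alcohol; 16 triisopropylsilyl trifluoromethanesulfonate
Product: 17 12-O-triisopropylsilyl ether of 15
Conditions: 16, 2,6-lutidine, CH2Cl2, −78 → 0 °C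
Reagents that add atoms: triisopropylsilyl trifluoromethanesulfonate, CC(C)[Si](OS(=O)(=O)C(F)(F)F)(C(C)C)C(C)C
Why: Silyl ether formation protects the only free hydroxyl so that it alone remains unacetylated at the end; no stereocentre is formed.

Step 7
Reactants: 18 dimethyl phosphite; 19 tert-butyl methacrylate
Product: 20 tert-butyl 3-(dimethoxyphosphoryl)-2-methylpropanoate (racemic)
Conditions: DBU (10 mol %), neat, rt
Reagents that add atoms: tert-butyl methacrylate, C=C(C)C(=O)OC(C)(C)C
Why: Base‑catalysed phospha‑Michael (Pudovik‑type) addition of the P–H bond to the methacrylate gives the racemic phosphonate, whose C17 centre is corrected in step 11.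

Step 8
Reactants: 17 silyl ether ester; 20 phosphonate
Product: 21 β-ketophosphonate (C9 ketone; epimers at C8 and C17)
Conditions: 20 (3 equiv), LiN(iPr)2 (3 equiv), THF, −78 °C; then 17, −78 → 0 °C; then AcOH
Reagents that add atoms: tert-butyl 3-(dimethoxyphosphoryl)-2-methylpropanoate, COP(=O)(OC)CC(C)C(=O)OC(C)(C)C
Why: Claisen‑type acylation of the α‑lithiated phosphonate by the ethyl ester (β‑ketophosphonate synthesis) is driven by deprotonation of the product by a second equivalent of anion; C8 and C17 form as mixtures that are erased (C8) or corrected (C17) later.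

Step 9
Reactants: 21 β-ketophosphonate; 22 acrolein
Product: 23 (7E)-dienone C9(=O)–C8[CH(CH3)CO2tBu]=C7H–CH=CH2 (C17 epimers)
Conditions: 22, Ba(OH)2·8H2O, THF/H2O (40:1), 0 °C → rt
Reagents that add atoms: acrolein, C=CC=O
Why: Horner–Wadsworth–Emmons olefination of the α‑branched β‑ketophosphonate gives the E‑configured trisubstituted C7=C8 bond (acyl group trans to the vinyl group).

Step 10
Reactants: 23 dienone
Product: 24 (9R)-dienol
Conditions: NaBH4, CeCl3·7H2O, MeOH, −78 °C
Reagents that add atoms: none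
Why: Luche 1,2‑reduction with Felkin–Anh attack of hydride anti to the quaternary C1 branch of the C10 stereocentre gives the 9R carbinol.

Step 11
Reactants: 24 dienol; 25 potassium peroxymonosulfate
Product: 28 hydroxy lactone (C7, C8, C17 as in the target; vinyl on C7), via vinyl epoxide 26 (not isolated), via lactone 17-epimer mixture 27 (not isolated)
Conditions: ent-Shi ketone (1,2:4,5-di-O-isopropylidene-β-L-erythro-2,3-hexodiulo-2,6-pyranose, 30 mol %), KHSO5 (as 2KHSO5·KHSO4·K2SO4), K2CO3, Bu4NHSO4, MeCN/CH2(OMe)2/aq. buffer pH 10.5, 0 °C; then camphorsulfonic acid (20 mol %), CH2Cl2, 0 °C → rt; then DBU (0.5 equiv), toluene, 60 °C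
Reagents that add atoms: potassium peroxymonosulfate, [K+].[O-]S(=O)(=O)OO
Why: Shi asymmetric epoxidation (chiral dioxirane, spiro transition state) oxidises only the trisubstituted C7=C8 bond on the face that fixes C8; acid then makes the tert‑butyl ester carbonyl open the vinyl epoxide at allylic C7 with inversion (γ‑lactone, loss of isobutene), and base equilibrates C17 to the epimer with the methyl trans to the C9 branch.

Step 12
Reactants: 28 hydroxy lactone diene
Product: 29 macrocyclic (5Z)-olefin (8,9-diol; O2,O14-ethylidene acetal; 12-O-silyl ether)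
Conditions: second-generation Hoveyda–Grubbs catalyst RuCl2(=CH–C6H4-2-OiPr)(H2IMes) (10 mol %), toluene (1 mM), 80 °C
Reagents that add atoms: none
Why: Ring‑closing metathesis between the isopropenyl and vinyl groups closes the ten‑membered ring, and the strain of the trans‑fused bicycle should favour the Z (in‑ring cis) trisubstituted C5=C6 bond.

Step 13
Reactants: 29 macrocyclic acetal
Product: 30 2,8,9,14-tetraol 12-O-triisopropylsilyl ether
Conditions: HS(CH2)3SH (3 equiv), BF3·OEt2 (1 equiv), CH2Cl2, −20 °C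
Reagents that add atoms: none
Why: Lewis‑acid transthioacetalisation moves the ethylidene unit to the dithiol and frees the 2‑ and 14‑hydroxyls without touching the silyl ether, lactone or alkene.

Step 14
Reactants: 30 tetraol; 31 acetic anhydride
Product: 32 2,9,14-triacetate 12-O-triisopropylsilyl ether
Conditions: 31 (6 equiv), pyridine, DMAP (10 mol %), CH2Cl2, rt
Reagents that add atoms: acetic anhydride, CC(=O)OC(C)=O
Why: DMAP‑catalysed acetylation esterifies the three secondary hydroxyls (C2, C9, C14) while the tertiary C8 hydroxyl stays free.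

Step 15
Reactants: 32 triacetate silyl ether
Product: 33 CNP0195208.4, (1R,2R,5Z,7R,8R,9R,10R,11S,12S,14R,17S)-2,9,14-triacetoxy-8,12-dihydroxybriar-5-en-18,7-olide
Conditions: HF·pyridine, THF, 0 °C → rt
Reagents that add atoms: none
Why: Fluoride‑mediated desilylation frees the C12 hydroxyl; acetates and lactone are stable to HF·pyridine.

**Compound list**

1 | (E)-1-(dimethylamino)pent-1-en-3-one | CCC(=O)/C=C/N(C)C | starting material
2 | tert-butyldimethylsilyl chloride | CC(C)(C)[Si](C)(C)Cl | starting material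
3 | potassium (1E,3Z)-1-(dimethylamino)penta-1,3-dien-3-olate | CN(C)/C=C/C([O-])=C/C.[K+] | intermediate (not isolated)
4 | (1E,3Z)-3-[(tert-butyldimethylsilyl)oxy]-N,N-dimethylpenta-1,3-dien-1-amine | CN(C)/C=C/C(O[Si](C)(C)C(C)(C)C)=C/C | intermediate
5 | ethyl (E)-3-methyl-4-oxobut-2-enoate | CCOC(=O)/C=C(\C)C=O | starting material
6 | 4-bromo-2-methylbut-1-ene | C=C(C)CCBr | starting material
7 | ethyl 3-[(tert-butyldimethylsilyl)oxy]-5-(dimethylamino)-6-formyl-2,6-dimethylcyclohex-3-ene-1-carboxylate; CHO cis to NMe2 and to the 2-methyl, trans to CO2Et (quaternary carbon = C1, ester-bearing carbon = C10) | CCOC(=O)[C@@H]2[C@@H](C)C(O[Si](C)(C)C(C)(C)C)=C[C@@H](N(C)C)[C@@]2(C)C=O | intermediate (not isolated)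
8 | bromomagnesium alkoxide of the (2R)-carbinol formed from 7 and the Grignard reagent | CCOC(=O)[C@@H]2[C@@H](C)C(O[Si](C)(C)C(C)(C)C)=C[C@@H](N(C)C)[C@@]2(C)[C@H](O[Mg]Br)CCC(C)=C | intermediate (not isolated)
9 | ethyl 2-[(1R)-1-hydroxy-4-methylpent-4-enyl]-2,6-dimethyl-5-oxocyclohex-3-ene-1-carboxylate; carbinol branch trans to CO2Et, 6-methyl trans to CO2Et (11-epimer) | CCOC(=O)[C@@H]2[C@@H](C)C(=O)C=C[C@@]2(C)[C@H](O)CCC(C)=C | intermediate
10 | dilithium alkoxide/cross-conjugated dienolate of 9 | CCOC(=O)[C@@H]2C(C)=C([O-])C=C[C@@]2(C)[C@H]([O-])CCC(C)=C.[Li+].[Li+] | intermediate (not isolated)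
11 | ethyl 2-[(1R)-1-hydroxy-4-methylpent-4-enyl]-2,6-dimethyl-5-oxocyclohex-3-ene-1-carboxylate; 6-methyl cis to CO2Et (C1, C2, C10, C11 as in the target) | CCOC(=O)[C@@H]2[C@H](C)C(=O)C=C[C@@]2(C)[C@H](O)CCC(C)=C | intermediate
12 | acetaldehyde | CC=O | starting material
13 | O2-(1-hydroxyethyl) hemiacetal of 11 | CCOC(=O)[C@@H]2[C@H](C)C(=O)C=C[C@@]2(C)[C@H](O[C@@H](C)O)CCC(C)=C | intermediate (not isolated)
14 | bicyclic ketone: ring A with C12=O, cis-fused 2-methyl-1,3-dioxane bridging O2 and O14 (acetal methyl equatorial, O14 cis to the C2 branch), 3-methylbut-3-enyl on C2, CO2Et = C9 | CCOC(=O)[C@@H]2[C@H](C)C(=O)C[C@H]3O[C@H](C)O[C@H](CCC(C)=C)[C@@]23C | intermediate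
15 | (12S)-alcohol of 14 (OH cis to O14, trans to the C11 methyl) | CCOC(=O)[C@@H]2[C@H](C)[C@@H](O)C[C@H]3O[C@H](C)O[C@H](CCC(C)=C)[C@@]23C | intermediate
16 | triisopropylsilyl trifluoromethanesulfonate | CC(C)[Si](OS(=O)(=O)C(F)(F)F)(C(C)C)C(C)C | starting material
17 | 12-O-triisopropylsilyl ether of 15 | CCOC(=O)[C@@H]2[C@H](C)[C@@H](O[Si](C(C)C)(C(C)C)C(C)C)C[C@H]3O[C@H](C)O[C@H](CCC(C)=C)[C@@]23C | intermediate
18 | dimethyl phosphite | CO[PH](=O)OC | starting material
19 | tert-butyl methacrylate | C=C(C)C(=O)OC(C)(C)C | starting material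
20 | tert-butyl 3-(dimethoxyphosphoryl)-2-methylpropanoate (racemic) | COP(=O)(OC)CC(C)C(=O)OC(C)(C)C | intermediate
21 | β-ketophosphonate: C9 ketone between ring A (C10) and C8H[P(O)(OMe)2]–C17H(CH3)–CO2tBu (epimers at C8 and C17) | CC(C(=O)OC(C)(C)C)C(P(=O)(OC)OC)C(=O)[C@@H]2[C@H](C)[C@@H](O[Si](C(C)C)(C(C)C)C(C)C)C[C@H]3O[C@H](C)O[C@H](CCC(C)=C)[C@@]23C | intermediate
22 | acrolein | C=CC=O | starting material
23 | (7E)-dienone C9(=O)–C8[C17H(CH3)CO2tBu]=C7H–CH=CH2 on ring A (C17 epimers) | CC(C(=O)OC(C)(C)C)/C(=C\C=C)C(=O)[C@@H]2[C@H](C)[C@@H](O[Si](C(C)C)(C(C)C)C(C)C)C[C@H]3O[C@H](C)O[C@H](CCC(C)=C)[C@@]23C | intermediate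
24 | (9R)-dienol from 23 (C17 epimers) | CC(C(=O)OC(C)(C)C)/C(=C\C=C)[C@H](O)[C@@H]2[C@H](C)[C@@H](O[Si](C(C)C)(C(C)C)C(C)C)C[C@H]3O[C@H](C)O[C@H](CCC(C)=C)[C@@]23C | intermediate
25 | potassium peroxymonosulfate (KHSO5) | [K+].[O-]S(=O)(=O)OO | starting material
26 | trans-7,8-epoxide of 24, oxygen on the face that becomes the 8-hydroxyl (C17 epimers) | CC(C(=O)OC(C)(C)C)[C@]4(O[C@H]4C=C)[C@H](O)[C@@H]2[C@H](C)[C@@H](O[Si](C(C)C)(C(C)C)C(C)C)C[C@H]3O[C@H](C)O[C@H](CCC(C)=C)[C@@]23C | intermediate (not isolated)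
27 | β-hydroxy-γ-vinyl-γ-lactone, C7 and C8 as in the target, C17 epimers | CC1C(=O)O[C@H](C=C)[C@@]1(O)[C@H](O)[C@@H]2[C@H](C)[C@@H](O[Si](C(C)C)(C(C)C)C(C)C)C[C@H]3O[C@H](C)O[C@H](CCC(C)=C)[C@@]23C | intermediate (not isolated)
28 | β-hydroxy-α-methyl-γ-vinyl-γ-lactone, C7, C8, C17 as in the target, with the (9R)-carbinol and the protected ring A | C[C@@H]1C(=O)O[C@H](C=C)[C@@]1(O)[C@H](O)[C@@H]2[C@H](C)[C@@H](O[Si](C(C)C)(C(C)C)C(C)C)C[C@H]3O[C@H](C)O[C@H](CCC(C)=C)[C@@]23C | intermediate
29 | briarane macrocycle: (5Z)-olefin, 8,9-diol, O2,O14-ethylidene acetal, 12-O-triisopropylsilyl ether, 18,7-lactone | O[C@@H]1[C@@H]2[C@H](C)[C@@H](O[Si](C(C)C)(C(C)C)C(C)C)C[C@@H](O[C@@H]5C)[C@@]2(C)[C@H](O5)CC/C(C)=C\[C@H]2OC(=O)[C@@H](C)[C@]12O | intermediate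
30 | 2,8,9,14-tetrahydroxy-12-(triisopropylsilyloxy)briar-5-en-18,7-olide, all centres as in the target | O[C@@H]1[C@@H]2[C@H](C)[C@@H](O[Si](C(C)C)(C(C)C)C(C)C)C[C@@H](O)[C@@]2(C)[C@H](O)CC/C(C)=C\[C@H]2OC(=O)[C@@H](C)[C@]12O | intermediate
31 | acetic anhydride | CC(=O)OC(C)=O | starting material
32 | 2,9,14-triacetoxy-8-hydroxy-12-(triisopropylsilyloxy)briar-5-en-18,7-olide, all centres as in the target | CC(=O)O[C@@H]1[C@@H]2[C@H](C)[C@@H](O[Si](C(C)C)(C(C)C)C(C)C)C[C@@H](OC(C)=O)[C@@]2(C)[C@H](OC(C)=O)CC/C(C)=C\[C@H]2OC(=O)[C@@H](C)[C@]12O | intermediate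
33 | CNP0195208.4, (1R,2R,5Z,7R,8R,9R,10R,11S,12S,14R,17S)-2,9,14-triacetoxy-8,12-dihydroxybriar-5-en-18,7-olide | CC(=O)O[C@@H]1[C@@H]2[C@H](C)[C@@H](O)C[C@@H](OC(C)=O)[C@@]2(C)[C@H](OC(C)=O)CC/C(C)=C\[C@H]2OC(=O)[C@@H](C)[C@]12O | target

**Step count**

Total steps: 15. Longest linear sequence: 14 (steps 1–6 and 8–15; step 7 is a one‑step side branch).

**Three steps most likely to fail, with fallbacks**

Step 2 (the proposed new cycloaddition): the diene/dienophile pair is more hindered than any shown under TADDOL catalysis, so rate or enantioselectivity may fall short. The fallback sets out from 5 and uses known chemistry. Pent-1-en-3-one is silylated (iPr3SiOTf, Et3N) to (3Z)-3-[(triisopropylsilyl)oxy]penta-1,3-diene F1. F1 and 5 are combined under the established cationic oxazaborolidine catalysis (protonated o‑tolyl‑CBS oxazaborolidine with triflimide counter‑ion, metal‑free) to give the formyl silyl enol ether F2. Addition of the Grignard reagent from 6 gives the carbinol F3; without the chelating amine the C2 epimers must be separated. Saegusa–Ito oxidation with Pd(OAc)2 (divalent palladium) converts the silyl enol ether into the enone, and the route is rejoined at 9.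

Step 8 (acylation of a secondary lithiated phosphonate by a hindered, axial ester): the fallback sets out from 17. Reduction with i‑Bu2AlH at −78 °C gives the aldehyde F4, the lithiated phosphonate from 20 adds to it to give the β‑hydroxyphosphonate F5, and Dess–Martin oxidation returns to 21.

Step 12 (ring‑closing metathesis to a ten‑membered ring with a trisubstituted olefin; dimerisation or the E isomer may dominate): the fallback sets out from 28. Ozonolysis of both terminal alkenes (O3; then PPh3) gives the keto aldehyde F6. Intramolecular McMurry coupling of the methyl ketone with the aldehyde (TiCl3(DME)1.5, Zn–Cu couple, DME, high dilution; low‑valent titanium) forms the C5=C6 bond and returns to 29.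

**Further compounds**

F1 | step 2 | (3Z)-3-[(triisopropylsilyl)oxy]penta-1,3-diene | C=C/C(O[Si](C(C)C)(C(C)C)C(C)C)=C/C
F2 | step 2 | ethyl 6-formyl-2,6-dimethyl-3-[(triisopropylsilyl)oxy]cyclohex-3-ene-1-carboxylate; CHO cis to the 2-methyl, trans to CO2Et | CCOC(=O)[C@@H]2[C@@H](C)C(O[Si](C(C)C)(C(C)C)C(C)C)=CC[C@@]2(C)C=O
F3 | step 2 | ethyl 6-[(1R)-1-hydroxy-4-methylpent-4-enyl]-2,6-dimethyl-3-[(triisopropylsilyl)oxy]cyclohex-3-ene-1-carboxylate | CCOC(=O)[C@@H]2[C@@H](C)C(O[Si](C(C)C)(C(C)C)C(C)C)=CC[C@@]2(C)[C@H](O)CCC(C)=C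
F4 | step 8 | C9 aldehyde corresponding to ester 17 | O=C[C@@H]2[C@H](C)[C@@H](O[Si](C(C)C)(C(C)C)C(C)C)C[C@H]3O[C@H](C)O[C@H](CCC(C)=C)[C@@]23C
F5 | step 8 | β-hydroxyphosphonate (C9 carbinol; epimers at C8, C9, C17) | CC(C(=O)OC(C)(C)C)C(P(=O)(OC)OC)C(O)[C@@H]2[C@H](C)[C@@H](O[Si](C(C)C)(C(C)C)C(C)C)C[C@H]3O[C@H](C)O[C@H](CCC(C)=C)[C@@]23C
F6 | step 12 | keto aldehyde from 28 (C5 methyl ketone, C6 aldehyde on C7) | C[C@@H]1C(=O)O[C@H](C=O)[C@@]1(O)[C@H](O)[C@@H]2[C@H](C)[C@@H](O[Si](C(C)C)(C(C)C)C(C)C)C[C@H]3O[C@H](C)O[C@H](CCC(C)=O)[C@@]23C
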